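(Readings and results come from a simulation with made-up constants.)

2.00 was the number I sent back when you asked about the flask: the moles of L charged per mole of D, which I called the L cover. You guessed that X, at 0.950 per D, would hold Q short.

| flask | D | X | L | remark | time |
|---|---|---|---|---|---|
| amber | 0.20 M | 0.285 M | 0.60 M | run made earlier |  |
| red | 0.45 M | 0.285 M | 0.60 M | run made earlier |  |
| blue | 0.30 M | 0.43 M | 0.60 M | run made earlier |  |
| flask | 0.30 M | 0.285 M | 0.600 M |  | 30 h |

| run | time / h | D / % | Q / % | E / % |
|---|---|---|---|---|
| amber | 1.33 | 28.6 | 72.4 | 0.1 |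
| amber | 3.00 | 5.5 | 94.6 | 0 |
| amber | 8.00 | 0 | 99.4 | 0.6 |
| amber | 20.0 | 0 | 99.1 | 1.0 |
| red | 2.50 | 8.9 | 90.4 | 0 |
| red | 6.00 | 0 | 98.9 | 0 |
| red | 12.0 | 0 | 99.4 | 0.2 |
| red | 20.0 | 0 | 99.7 | 0 |
| blue | 2.50 | 8.0 | 90.4 | 0.9 |
| blue | 6.00 | 0.7 | 99.1 | 0 |
| blue | 12.0 | 0 | 99.9 | 0.9 |
| blue | 20.0 | 0.2 | 99.9 | 0.5 |

(standard deviation of a reading: 0.5 percentage points)

- the reaction counts as stopped when no species that holds the D changes by six tenths of a point or more over the second half of the time

- why nothing more happens at 30 h, or that something still does (it is still moving / all of D has reacted / forward and back rates have come level / L has run out first)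
- conversion of D at 30 h
- amount of Q at 30 h, in percent of the D charged

The red run spoke against your hunch: it read Q at 99.7% after 20.0 h with X at 0.633 per D, so Q did not take X one for one. No run read L, so I assumed that each Q took one L. Q, as a share of the D charged, then could not pass the cover, nor the whole charge of D. For the flask that ceiling was 100%. But red's cover of 1.33 also stood above one, so that run did not test the assumption.

Taking the decay as first order, I read a half-life of D near 0.736 h from amber's first reading, far shorter than the 30 h of the flask. So I expected D to read zero and Q to read the ceiling, give or take the scatter.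

The forecast, made from the same runs, said all of D has reacted, with conversion 100% and Q 99.6%, and it found “no sign of an equilibrium”. Its Q came from the late readings, mine was a ceiling.

In the flask, all of D has reacted, with conversion 100% and Q 99.7%, so the forecast held.

    D → J (k = 0.0161 min⁻¹)
    X + J ⇌ E (K = 0.990 L mol⁻¹, k = 49.3 L mol⁻¹ min⁻¹)
    L + J → Q (k = 48.8 L mol⁻¹ min⁻¹)
    2 X → Z (k = 0.298 L mol⁻¹ min⁻¹)
    J → G (k = 0.0689 min⁻¹)

In the flask, the half-life of D passing into J was 0.72 h at 0.718 h, far shorter than the 30 h allowed, and L stood at 50% of its charge at 30.0 h, close to the 50.0% that a cover of 2.00 leaves at one L for each D charged. The neighbour flask with 0.75 M of D had a cover of 0.800, and there L was the limiting reagent: it fell to 0% of its charge, G reached 20.0%, and Q stood at 80.0%, on its ceiling of 80.0%.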